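**Plan**

- Cuts, in retrosynthetic order: the C4–C5 double bond of ring A is removed first, leaving a 4,5-dihydrobenzofuran with O6 held as an enol ether. Then the furan bond O1–C7a is cut to a 1,4-diketone, then C3–C3a (enolate alkylation), and last C7–C1′ (geranyl), back to cyclohexane-1,3-dione.
- Enabling feature: C6–O, C7–geranyl and C7a–O1 of ring A form a 2-alkyl-1,3-dioxygenated triad, which is 2-geranylcyclohexane-1,3-dione. Its α′ carbon is C3a, so its carbonyl carbon C7a sits 1,4 to the aryl ketone carbon C2.
- Forward order: geranyl goes onto the dione, the ethyl vinylogous ester is alkylated at C3a with a silylated aryl bromomethyl ketone, and furan ring B closes on the still saturated ring A. Ring A is aromatised last (enol ether hydrolysis, enol silylation, DDQ), and three silyl groups are removed.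
- Stereochemistry: the target has no stereocentre. Its only stereo element, the E C2′=C3′ alkene, comes with geranyl bromide and is never touched; the centres that appear at C3a and C7 on the way are racemic and are erased.

Key step: step 6

Remark: ring positions are given in the benzofuran numbering of the target (O1, C2, C3, C3a, C4 to C7, C7a; geranyl carbons primed). "Geranyl" means (2E)-3,7-dimethylocta-2,6-dien-1-yl and TBS means tert-butyldimethylsilyl. Cyclohexane-1,3-dione, geranyl bromide and 3,5-dihydroxyacetophenone are taken as commercial.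

**Route**

Step 1
Reactants: 1 cyclohexane-1,3-dione; 2 geranyl bromide, (2E)-1-bromo-3,7-dimethylocta-2,6-diene
Product: 3 2-geranylcyclohexane-1,3-dione
Conditions: KOH (1 equiv), H2O, 1 in excess, rt, vigorous stirring; acidic work-up
Reagents that add atoms: none
Why: C-alkylation of a 1,3-dione enolate with an allylic bromide (SN2) in water, where hydrogen bonding to the enolate oxygens steers the soft electrophile to C2 and the E alkene is carried over unchanged; the excess of dione limits a second alkylation.

Step 2
Reactants: 3 2-geranylcyclohexane-1,3-dione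
Product: 4 3-ethoxy-2-geranylcyclohex-2-en-1-one
Conditions: Et2SO4, K2CO3, acetone, reflux
Reagents that add atoms: diethyl sulfate, CCOS(=O)(=O)OCC
Why: O-alkylation of the potassium enolate of a 2-substituted 1,3-dione by the hard electrophile diethyl sulfate gives the vinylogous ester without acid, so the enol cannot add to the C2′=C3′ alkene as it could under acid-catalysed enol etherification.

Step 3
Reactants: 5 3,5-dihydroxyacetophenone
Product: 6 1-[3,5-bis(tert-butyldimethylsilyloxy)phenyl]ethan-1-one
Conditions: TBSCl (2.4 equiv), imidazole, DMF, rt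
Reagents that add atoms: tert-butyldimethylsilyl chloride, CC(C)(C)[Si](C)(C)Cl
Why: Silylation of both phenols with a silyl chloride and imidazole gives aryl silyl ethers that should survive the enolate, weak-acid and DDQ steps and leave with fluoride at the end.

Step 4
Reactants: 6 1-[3,5-bis(tert-butyldimethylsilyloxy)phenyl]ethan-1-one
Product: 8 2-bromo-1-[3,5-bis(tert-butyldimethylsilyloxy)phenyl]ethan-1-one, via trimethylsilyl enol ether 7 (not isolated)
Conditions: LiN(SiMe3)2 added to 6 and Me3SiCl, THF, −78 °C; then NBS, THF, 0 °C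
Reagents that add atoms: N-bromosuccinimide, O=C1CCC(=O)N1Br; chlorotrimethylsilane, C[Si](C)(C)Cl (its silyl group is found in 7 only)
Why: Enolisation of the methyl ketone in the presence of Me3SiCl gives the enol silane, and its electrophilic α-bromination with NBS is acid-free, should stop at the monobromide and should spare the silyloxy-substituted ring.

Step 5
Reactants: 4 3-ethoxy-2-geranylcyclohex-2-en-1-one; 8 2-bromo-1-[3,5-bis(tert-butyldimethylsilyloxy)phenyl]ethan-1-one
Product: 10 6-{2-[3,5-bis(tert-butyldimethylsilyloxy)phenyl]-2-oxoethyl}-3-ethoxy-2-geranylcyclohex-2-en-1-one (racemic), via lithium dienolate 9 (not isolated)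
Conditions: LiN(i-Pr)2 (0.95 equiv based on 4), THF, −78 °C; then 8, DMPU, −78 to −40 °C
Reagents that add atoms: lithium diisopropylamide, CC(C)N([Li])C(C)C (its lithium is found in 9 only)
Why: Stork–Danheiser kinetic deprotonation at the α′ carbon (future C3a) gives the cross-conjugated dienolate, which displaces bromide from the α-bromo ketone in an SN2 alkylation that forms C3–C3a; the slight deficit of base keeps amide away from 8, and the new centre is racemic and is erased in step 6.

Step 6
Reactants: 10 6-{2-[3,5-bis(tert-butyldimethylsilyloxy)phenyl]-2-oxoethyl}-3-ethoxy-2-geranylcyclohex-2-en-1-one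
Product: 11 6-ethoxy-7-geranyl-2-[3,5-bis(tert-butyldimethylsilyloxy)phenyl]-4,5-dihydro-1-benzofuran
Conditions: pyridinium p-toluenesulfonate (0.2 equiv), 4 Å molecular sieves, toluene, 80 °C
Reagents that add atoms: none
Why: The weak acid protonates the vinylogous ester carbonyl, the more basic of the two; the enol of the aryl ketone adds through its oxygen to C7a; the hemiketal loses water with help from O1 and the ethoxy-substituted C6=C7 bond; and loss of the C3a proton gives the furan. The closest known reaction is the Paal–Knorr furan synthesis from 1,4-diketones. Ring B closes by 5-exo-trig attack of oxygen on the ring carbonyl carbon, which forms the O1–C7a bond. No stereocentre is formed, and the racemic centre at C3a of 10 is erased. The step needs O-cyclisation to win over hydrolysis of the enol ether and over acid-initiated cyclisation of the geranyl chain: only the C7a carbonyl lies 1,4 to the aryl ketone, the sieves take up the water, and the weak acid should not protonate trisubstituted alkenes. Any ketone 12 formed by adventitious hydrolysis is the product of step 7 and can be carried along.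

Step 7
Reactants: 11 6-ethoxy-7-geranyl-2-[3,5-bis(tert-butyldimethylsilyloxy)phenyl]-4,5-dihydro-1-benzofuran
Product: 12 7-geranyl-2-[3,5-bis(tert-butyldimethylsilyloxy)phenyl]-4,5-dihydro-1-benzofuran-6(7H)-one (racemic)
Conditions: 0.5 M aq. HCl, THF, 0 °C, under argon; used at once
Reagents that add atoms: water, O
Why: Acid-catalysed enol ether hydrolysis: protonation at C7 gives the C6 oxocarbenium ion, water adds and ethanol leaves, while the aryl silyl ethers, the furan and the geranyl alkenes should tolerate cold dilute acid; the C7 centre is racemic and is made planar again in step 8.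

Step 8
Reactants: 12 7-geranyl-2-[3,5-bis(tert-butyldimethylsilyloxy)phenyl]-4,5-dihydro-1-benzofuran-6(7H)-one
Product: 13 6-(tert-butyldimethylsilyloxy)-7-geranyl-2-[3,5-bis(tert-butyldimethylsilyloxy)phenyl]-4,5-dihydro-1-benzofuran
Conditions: TBSOTf, Et3N, CH2Cl2, 0 °C
Reagents that add atoms: tert-butyldimethylsilyl trifluoromethanesulfonate, CC(C)(C)[Si](C)(C)OS(=O)(=O)C(F)(F)F
Why: Soft enolisation with a silyl triflate and an amine removes the most acidic proton, C7–H between the ketone and the furan, and should give the thermodynamic furan-conjugated silyl dienol ether; the C5=C6 regioisomer, if formed, would also be aromatised in step 9.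

Step 9
Reactants: 13 6-(tert-butyldimethylsilyloxy)-7-geranyl-2-[3,5-bis(tert-butyldimethylsilyloxy)phenyl]-4,5-dihydro-1-benzofuran
Product: 14 6-(tert-butyldimethylsilyloxy)-7-geranyl-2-[3,5-bis(tert-butyldimethylsilyloxy)phenyl]-1-benzofuran
Conditions: DDQ (1.0 equiv), 2,4,6-collidine, CH2Cl2, 0 °C
Reagents that add atoms: none
Why: Quinone dehydrogenation: DDQ abstracts hydride from C4 to give a cation delocalised through the furan onto the silyloxy-bearing C6, and loss of the C5 proton gives the aryl silyl ether, as known for silyl dienol ethers of cyclohexenones; the O-silyl cap blocks the chromene-forming oxidation of an ortho-geranyl phenol, and one equivalent at 0 °C should spare the allylic positions.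

Step 10
Reactants: 14 6-(tert-butyldimethylsilyloxy)-7-geranyl-2-[3,5-bis(tert-butyldimethylsilyloxy)phenyl]-1-benzofuran
Product: 15 5-{7-[(2E)-3,7-dimethylocta-2,6-dien-1-yl]-6-hydroxy-1-benzofuran-2-yl}benzene-1,3-diol (target)
Conditions: Bu4NF (3.3 equiv), AcOH, THF, 0 °C to rt
Reagents that add atoms: none
Why: Fluoride-induced cleavage of the three aryl silyl ethers, driven by the Si–F bond, with acetic acid present so that the electron-rich phenoxides are protonated as they form and the E alkene is left alone.

**Compound list**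

1 | cyclohexane-1,3-dione | O=C1CCCC(=O)C1 | starting material
2 | geranyl bromide, (2E)-1-bromo-3,7-dimethylocta-2,6-diene | CC(C)=CCC/C(C)=C/CBr | starting material
3 | 2-geranylcyclohexane-1,3-dione | O=C1CCCC(=O)C1C/C=C(\C)CCC=C(C)C | intermediate
4 | 3-ethoxy-2-geranylcyclohex-2-en-1-one | CCOC1=C(C/C=C(\C)CCC=C(C)C)C(=O)CCC1 | intermediate
5 | 3,5-dihydroxyacetophenone | CC(=O)c1cc(O)cc(O)c1 | starting material
6 | 1-[3,5-bis(tert-butyldimethylsilyloxy)phenyl]ethan-1-one | CC(=O)c1cc(O[Si](C)(C)C(C)(C)C)cc(O[Si](C)(C)C(C)(C)C)c1 | intermediate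
7 | {1-[3,5-bis(tert-butyldimethylsilyloxy)phenyl]ethenyloxy}trimethylsilane | C=C(O[Si](C)(C)C)c1cc(O[Si](C)(C)C(C)(C)C)cc(O[Si](C)(C)C(C)(C)C)c1 | intermediate
8 | 2-bromo-1-[3,5-bis(tert-butyldimethylsilyloxy)phenyl]ethan-1-one | BrCC(=O)c1cc(O[Si](C)(C)C(C)(C)C)cc(O[Si](C)(C)C(C)(C)C)c1 | intermediate
9 | lithium 3-ethoxy-2-geranylcyclohexa-1,5-dien-1-olate (α′ dienolate of 4) | CCOC1=C(C/C=C(\C)CCC=C(C)C)C(O[Li])=CCC1 | intermediate
10 | 6-{2-[3,5-bis(tert-butyldimethylsilyloxy)phenyl]-2-oxoethyl}-3-ethoxy-2-geranylcyclohex-2-en-1-one (racemic) | CCOC1=C(C/C=C(\C)CCC=C(C)C)C(=O)C(CC(=O)c2cc(O[Si](C)(C)C(C)(C)C)cc(O[Si](C)(C)C(C)(C)C)c2)CC1 | intermediate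
11 | 6-ethoxy-7-geranyl-2-[3,5-bis(tert-butyldimethylsilyloxy)phenyl]-4,5-dihydro-1-benzofuran | CCOC1=C(C/C=C(\C)CCC=C(C)C)c2oc(-c3cc(O[Si](C)(C)C(C)(C)C)cc(O[Si](C)(C)C(C)(C)C)c3)cc2CC1 | intermediate
12 | 7-geranyl-2-[3,5-bis(tert-butyldimethylsilyloxy)phenyl]-4,5-dihydro-1-benzofuran-6(7H)-one (racemic) | O=C1CCc2cc(-c3cc(O[Si](C)(C)C(C)(C)C)cc(O[Si](C)(C)C(C)(C)C)c3)oc2C1C/C=C(\C)CCC=C(C)C | intermediate
13 | 6-(tert-butyldimethylsilyloxy)-7-geranyl-2-[3,5-bis(tert-butyldimethylsilyloxy)phenyl]-4,5-dihydro-1-benzofuran | CC(C)(C)[Si](C)(C)OC1=C(C/C=C(\C)CCC=C(C)C)c2oc(-c3cc(O[Si](C)(C)C(C)(C)C)cc(O[Si](C)(C)C(C)(C)C)c3)cc2CC1 | intermediate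
14 | 6-(tert-butyldimethylsilyloxy)-7-geranyl-2-[3,5-bis(tert-butyldimethylsilyloxy)phenyl]-1-benzofuran | CC(C)(C)[Si](C)(C)Oc1ccc2cc(-c3cc(O[Si](C)(C)C(C)(C)C)cc(O[Si](C)(C)C(C)(C)C)c3)oc2c1C/C=C(\C)CCC=C(C)C | intermediate
15 | 5-{7-[(2E)-3,7-dimethylocta-2,6-dien-1-yl]-6-hydroxy-1-benzofuran-2-yl}benzene-1,3-diol | CC(C)=CCC/C(C)=C/Cc1c(O)ccc2cc(-c3cc(O)cc(O)c3)oc12 | target

**Step count and risks**

Total step count: 10. Longest linear sequence: 8 steps (steps 1, 2, 5 to 10 from compound 1; equally steps 3 to 10 from compound 5).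

Steps most likely to fail:

1. Step 5. The dienolate may take a proton from the acidic bromo ketone, or add to its carbonyl group and close to an epoxide, instead of displacing bromide. The fallback sets out from 4 and builds the same 1,4-diketone by acyl anion addition. The lithium dienolate of 4 is treated with dimethyl(methylidene)ammonium iodide (Mannich reaction) to give 6-[(dimethylamino)methyl]-3-ethoxy-2-geranylcyclohex-2-en-1-one F1. Commercial 3,5-dihydroxybenzaldehyde is silylated (TBSCl, imidazole, DMF) to 3,5-bis(tert-butyldimethylsilyloxy)benzaldehyde F2. F1 and F2 are heated with catalytic 3-benzyl-5-(2-hydroxyethyl)-4-methylthiazolium chloride and Et3N in dioxane at 80 °C. Under these conditions F1 should lose dimethylamine to give 3-ethoxy-2-geranyl-6-methylidenecyclohex-2-en-1-one F3, and the thiazolium-bound acyl anion of F2 adds to its methylidene carbon (Stetter reaction). The fallback comes back to the route at 10.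

2. Step 6. Ring closure may stall because the vinylogous ester carbonyl is a weak electrophile, or the released water may cleave the enol ether before cyclisation, giving mixtures. The fallback sets out from 10. The vinylogous ester is hydrolysed first (1 M aq. HCl, THF, rt) to 4-{2-[3,5-bis(tert-butyldimethylsilyloxy)phenyl]-2-oxoethyl}-2-geranylcyclohexane-1,3-dione F4. The enolised dione of F4 and the aryl ketone are then cyclodehydrated with pyridinium p-toluenesulfonate in toluene at 60 °C. This is the Paal–Knorr closure on a true 1,3-dione; only the carbonyl next to the substituted carbon is 1,4 to the aryl ketone. It should give the ketone directly, and the fallback comes back to the route at 12.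

3. Step 1. O-alkylation and a second alkylation at C2 may compete with the single C-alkylation in water. The fallback sets out from 2. Commercial 1,5-dimethoxycyclohexa-1,4-diene is lithiated with t-BuLi in THF at −78 °C at the methylene between the two enol ether carbons and alkylated with 2 to give 6-geranyl-1,5-dimethoxycyclohexa-1,4-diene F5. Hydrolysis of both enol ethers (1 M aq. HCl, acetone, rt) leads back to the route at 3.

**Further compounds**

F1 | step 5 | 6-[(dimethylamino)methyl]-3-ethoxy-2-geranylcyclohex-2-en-1-one (racemic) | CCOC1=C(C/C=C(\C)CCC=C(C)C)C(=O)C(CN(C)C)CC1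
F2 | step 5 | 3,5-bis(tert-butyldimethylsilyloxy)benzaldehyde | O=Cc1cc(O[Si](C)(C)C(C)(C)C)cc(O[Si](C)(C)C(C)(C)C)c1
F3 | step 5 | 3-ethoxy-2-geranyl-6-methylidenecyclohex-2-en-1-one | CCOC1=C(C/C=C(\C)CCC=C(C)C)C(=O)C(=C)CC1
F4 | step 6 | 4-{2-[3,5-bis(tert-butyldimethylsilyloxy)phenyl]-2-oxoethyl}-2-geranylcyclohexane-1,3-dione | O=C1CCC(CC(=O)c2cc(O[Si](C)(C)C(C)(C)C)cc(O[Si](C)(C)C(C)(C)C)c2)C(=O)C1C/C=C(\C)CCC=C(C)C
F5 | step 1 | 6-geranyl-1,5-dimethoxycyclohexa-1,4-diene | COC1=CCC=C(OC)C1C/C=C(\C)CCC=C(C)C
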